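**Strategy.** Both diterpene halves carry the same decalin (labdane numbering), so it is built once, as aldehyde 19, from an acyclic chain. The exocyclic methylene C8=C17 is read as a masked C8 ketone. C5 is then α to a C6 aldehyde and C10 is β to the C8 carbonyl, so the C5–C10 ring-fusion bond is a Michael retron. An amine-catalysed intramolecular Michael addition of keto-aldehyde 11 closes ring A at C5–C10, setting C5 by catalyst control and the quaternary C10 by relay; aldol condensation then closes ring B. C9 is set later by equilibration. Olefination and aldol chemistry on 19 give the acid half and the (R)-hydroxylactone half, which are joined by esterification.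

Key step: step 6

Assumptions: ring A is C1–C5 with C10, ring B is C5–C10, C17 is the exocyclic CH2 and C11–C16 the side chain, in both units. The sense of induction in step 6 is assigned from the usual steric-shielding model of diarylprolinol silyl ethers; if the opposite sense is found, the enantiomeric catalyst is used.

Step 1
Reactants: 1 5-chloropent-1-yne; 2 acetaldehyde
Product: 4 (3E)-7-chloro-4-methylhept-3-en-2-ol (racemic), via alkenylalane 3 (not isolated)
Conditions: Me3Al, Cp2ZrCl2 (20 mol%), CH2Cl2, 0 °C to rt; volatiles removed; n-BuLi, THF, −78 °C; 2, −78 °C to rt; aq. HCl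
Reagents that add atoms: trimethylaluminium, C[Al](C)C
Why: Zirconium-catalysed carboalumination (Negishi) adds Me and Al syn across the terminal alkyne to give the (E)-alkenylalane, whose ate complex adds to acetaldehyde with retention of geometry; the racemic carbinol centre is erased in step 5.

Step 2
Reactants: 4 (3E)-7-chloro-4-methylhept-3-en-2-ol
Product: 5 tert-butyl{[(3E)-7-chloro-4-methylhept-3-en-2-yl]oxy}dimethylsilane
Conditions: tBuMe2SiCl, imidazole, DMF, rt
Reagents that add atoms: tert-butyldimethylsilyl chloride, CC(C)(C)[Si](C)(C)Cl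
Why: Silylation masks the alcohol so that the alkyl chloride can be turned into a Grignard reagent.

Step 3
Reactants: 5 tert-butyl{[(3E)-7-chloro-4-methylhept-3-en-2-yl]oxy}dimethylsilane; 6 3-methylbut-2-enal
Product: 9 (7E)-9-[(tert-butyldimethylsilyl)oxy]-3,3,7-trimethyldec-7-enal, via Grignard reagent 7 (not isolated), via silyl enol ether 8 (not isolated)
Conditions: Mg, THF, reflux; then CuBr·SMe2 (5 mol%), Me3SiCl, 6, THF, −78 °C; aq. citric acid
Reagents that add atoms: none
Why: Copper-catalysed conjugate addition of the Grignard reagent to the β,β-disubstituted enal builds the quaternary gem-dimethyl carbon C4; chlorosilane trapping of the enolate suppresses 1,2-addition and mild acid releases the aldehyde.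

Step 4
Reactants: 9 (7E)-9-[(tert-butyldimethylsilyl)oxy]-3,3,7-trimethyldec-7-enal
Product: 10 (7E)-9-hydroxy-3,3,7-trimethyldec-7-enal
Conditions: Bu4NF, AcOH, THF, 0 °C to rt
Reagents that add atoms: none
Why: Buffered fluoride cleaves the silyl ether without aldol side reactions of the hindered aldehyde.

Step 5
Reactants: 10 (7E)-9-hydroxy-3,3,7-trimethyldec-7-enal
Product: 11 (7E)-3,3,7-trimethyl-9-oxodec-7-enal
Conditions: MnO2, CH2Cl2, rt
Reagents that add atoms: none
Why: Manganese dioxide oxidises the allylic alcohol selectively to the (E)-enone and leaves the saturated aldehyde untouched.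

Step 6
Reactants: 11 (7E)-3,3,7-trimethyl-9-oxodec-7-enal
Product: 13 (4aS,8aR)-5,5,8a-trimethyl-4a,5,6,7,8,8a-hexahydronaphthalen-2(1H)-one, via Michael adduct 12 (not isolated)
Conditions: (R)-2-[diphenyl(trimethylsilyloxy)methyl]pyrrolidine (20 mol%), 4-nitrobenzoic acid (20 mol%), toluene, 50 °C, to full conversion; then p-TsOH·H2O (20 mol%), 80 °C
Reagents that add atoms: none
Why: Proposed new method: the amine condenses with the aldehyde of 11 to an (E)-enamine whose carbon C5 adds to the acid-activated enone carbon C10 in a 6-exo-trig conjugate addition that closes ring A; hydrolysis gives 12, and acid then drives the 6-(enolexo)-exo-trig aldol condensation of the methyl ketone carbon C7 onto the C6 aldehyde, closing ring B with loss of water and making the sequence irreversible. The closest known reaction type is the amine-catalysed enantioselective intramolecular Michael addition of formyl enones (organocatalytic Robinson annulation), established for β-monosubstituted enones; the extension is the β,β-disubstituted acceptor that makes C10 quaternary. C5 is set by the catalyst, whose diphenyl(silyloxy)methyl group shields one enamine face so that C10 bonds to the Re face of C5. C10 is relayed from C5 through a chair transition state with the enamine and the enone carbon C9 both pseudo-equatorial and the C10 methyl axial, which gives the trans relation. The step needs enamine formation at the aldehyde and not at the conjugated methyl ketone (the aldehyde condenses faster) and 6-exo closure, which the three-carbon tether and the gem-dimethyl group at C4 favour. A minor cis adduct would later epimerise at C5 through the dienol and lower the enantiomeric purity, so the mildest acid that dehydrates is used.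

Step 7
Reactants: 13 (4aS,8aR)-5,5,8a-trimethyl-4a,5,6,7,8,8a-hexahydronaphthalen-2(1H)-one; 14 methyl bromoacetate
Product: 15 methyl 2-[(1S,4aS,8aS)-5,5,8a-trimethyl-2-oxo-1,2,4a,5,6,7,8,8a-octahydronaphthalen-1-yl]acetate
Conditions: LiN(iPr)2, THF, −78 °C; 14, DMPU, −78 to −30 °C
Reagents that add atoms: none
Why: Kinetic deprotonation of the enone can only give the cross-conjugated dienolate at C9, so alkylation is regiospecific; the electrophile should enter anti to the angular methyl, and this C9 centre is corrected in step 8.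

Step 8
Reactants: 15 methyl 2-[(1S,4aS,8aS)-5,5,8a-trimethyl-2-oxo-1,2,4a,5,6,7,8,8a-octahydronaphthalen-1-yl]acetate
Product: 17 methyl 2-[(1R,4aS,8aS)-5,5,8a-trimethyl-2-oxodecahydronaphthalen-1-yl]acetate, via 1-epi keto ester 16 (not isolated)
Conditions: H2 (1 atm), Pd/C, EtOAc, rt; filter; K2CO3, MeOH, rt
Reagents that add atoms: none
Why: Hydrogenation saturates the C6–C7 enone double bond, and base equilibration through the C8 enolate moves the C9 side chain to the equatorial position, which is the natural 9S configuration of the trans-decalin.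

Step 9
Reactants: 17 methyl 2-[(1R,4aS,8aS)-5,5,8a-trimethyl-2-oxodecahydronaphthalen-1-yl]acetate
Product: 18 methyl 2-[(1S,4aS,8aS)-5,5,8a-trimethyl-2-methylidenedecahydronaphthalen-1-yl]acetate
Conditions: Ph3PCH3Br, KOtBu, toluene, 80 °C
Reagents that add atoms: methyltriphenylphosphonium bromide, C[P+](c1ccccc1)(c1ccccc1)c1ccccc1.[Br-]
Why: Wittig methylenation turns the C8 ketone into the exocyclic C8=C17 alkene; any epimerisation at C9 under the basic conditions returns the same thermodynamic isomer.

Step 10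
Reactants: 18 methyl 2-[(1S,4aS,8aS)-5,5,8a-trimethyl-2-methylidenedecahydronaphthalen-1-yl]acetate
Product: 19 2-[(1S,4aS,8aS)-5,5,8a-trimethyl-2-methylidenedecahydronaphthalen-1-yl]acetaldehyde
Conditions: iBu2AlH, CH2Cl2, −78 °C; Rochelle salt work-up
Reagents that add atoms: none
Why: Partial reduction of the methyl ester at low temperature stops at the tetrahedral aluminium acetal and gives the C12 aldehyde common to both halves.

Step 11
Reactants: 20 triethyl phosphonoacetate; 21 2-bromo-1,1-dimethoxyethane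
Product: 22 ethyl 2-(diethoxyphosphoryl)-4,4-dimethoxybutanoate
Conditions: NaH, DMF, 0 °C; 21, NaI (cat.), 90 °C
Reagents that add atoms: none
Why: C-Alkylation of the phosphonoacetate anion installs C14 and the masked C15 aldehyde on the olefination reagent.

Step 12
Reactants: 19 2-[(1S,4aS,8aS)-5,5,8a-trimethyl-2-methylidenedecahydronaphthalen-1-yl]acetaldehyde; 22 ethyl 2-(diethoxyphosphoryl)-4,4-dimethoxybutanoate
Product: 23 ethyl (2E)-2-(2,2-dimethoxyethyl)-4-[(1S,4aS,8aS)-5,5,8a-trimethyl-2-methylidenedecahydronaphthalen-1-yl]but-2-enoate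
Conditions: NaH, THF, 0 °C to rt
Reagents that add atoms: none
Why: Horner–Wadsworth–Emmons olefination forms the trisubstituted C12=C13 alkene, the (E) isomer (ester anti to C11) being expected to predominate under equilibrating conditions; any (Z) isomer is removed by chromatography.

Step 13
Reactants: 23 ethyl (2E)-2-(2,2-dimethoxyethyl)-4-[(1S,4aS,8aS)-5,5,8a-trimethyl-2-methylidenedecahydronaphthalen-1-yl]but-2-enoate
Product: 24 (2E)-2-(2,2-dimethoxyethyl)-4-[(1S,4aS,8aS)-5,5,8a-trimethyl-2-methylidenedecahydronaphthalen-1-yl]but-2-enoic acid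
Conditions: LiOH, THF/MeOH/H2O, 45 °C; aq. HCl to pH 4 at 0 °C
Reagents that add atoms: lithium hydroxide, [Li+].[OH-]
Why: Saponification frees the C16 acid while the dimethyl acetal, which is stable to base, keeps the C15 aldehyde masked.

Step 14
Reactants: 25 (R)-4-hydroxydihydrofuran-2(3H)-one
Product: 26 (R)-4-[(tert-butyldimethylsilyl)oxy]dihydrofuran-2(3H)-one
Conditions: tBuMe2SiCl, imidazole, DMF, rt
Reagents that add atoms: tert-butyldimethylsilyl chloride, CC(C)(C)[Si](C)(C)Cl
Why: The purchased C14 stereocentre is protected as a silyl ether, a poor leaving group that tolerates enolate formation at low temperature.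

Step 15
Reactants: 26 (R)-4-[(tert-butyldimethylsilyl)oxy]dihydrofuran-2(3H)-one; 19 2-[(1S,4aS,8aS)-5,5,8a-trimethyl-2-methylidenedecahydronaphthalen-1-yl]acetaldehyde
Product: 27 (4R)-4-[(tert-butyldimethylsilyl)oxy]-3-{1-hydroxy-2-[(1S,4aS,8aS)-5,5,8a-trimethyl-2-methylidenedecahydronaphthalen-1-yl]ethyl}dihydrofuran-2(3H)-one (3,4-trans; both carbinol epimers)
Conditions: LiN(iPr)2, THF, −78 °C, short enolisation; 19, −78 °C; aq. NH4Cl
Reagents that add atoms: none
Why: Aldol addition of the lithium lactone enolate to 19 forms the C12–C13 bond anti to the silyloxy group; the two new centres are erased in step 16, so their ratio does not matter.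

Step 16
Reactants: 27 (4R)-4-[(tert-butyldimethylsilyl)oxy]-3-{1-hydroxy-2-[(1S,4aS,8aS)-5,5,8a-trimethyl-2-methylidenedecahydronaphthalen-1-yl]ethyl}dihydrofuran-2(3H)-one
Product: 29 (3E,4R)-4-[(tert-butyldimethylsilyl)oxy]-3-{2-[(1S,4aS,8aS)-5,5,8a-trimethyl-2-methylidenedecahydronaphthalen-1-yl]ethylidene}dihydrofuran-2(3H)-one, via mesylate 28 (not isolated)
Conditions: MsCl, Et3N, CH2Cl2, 0 °C; then DBU, rt
Reagents that add atoms: none
Why: E1cB elimination expels the mesylate and not the silyloxy group, giving the conjugated alkylidene lactone; the (E) isomer (carbonyl anti to C11) is expected to dominate and C14 is untouched.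

Step 17
Reactants: 29 (3E,4R)-4-[(tert-butyldimethylsilyl)oxy]-3-{2-[(1S,4aS,8aS)-5,5,8a-trimethyl-2-methylidenedecahydronaphthalen-1-yl]ethylidene}dihydrofuran-2(3H)-one
Product: 30 (3E,4R)-4-hydroxy-3-{2-[(1S,4aS,8aS)-5,5,8a-trimethyl-2-methylidenedecahydronaphthalen-1-yl]ethylidene}dihydrofuran-2(3H)-one (isocoronarin D)
Conditions: HF·pyridine, pyridine, THF, 0 °C to rt
Reagents that add atoms: none
Why: Buffered fluoride removes the silyl ether without base-induced isomerisation of the alkylidene lactone or acid-induced migration of the exocyclic alkene.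

Step 18
Reactants: 24 (2E)-2-(2,2-dimethoxyethyl)-4-[(1S,4aS,8aS)-5,5,8a-trimethyl-2-methylidenedecahydronaphthalen-1-yl]but-2-enoic acid; 30 isocoronarin D
Product: 32 (3R,4E)-5-oxo-4-{2-[(1S,4aS,8aS)-5,5,8a-trimethyl-2-methylidenedecahydronaphthalen-1-yl]ethylidene}tetrahydrofuran-3-yl (2E)-2-(2,2-dimethoxyethyl)-4-[(1S,4aS,8aS)-5,5,8a-trimethyl-2-methylidenedecahydronaphthalen-1-yl]but-2-enoate, via mixed anhydride 31 (not isolated)
Conditions: 2,4,6-trichlorobenzoyl chloride, Et3N, THF, rt; then 30, DMAP, toluene, rt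
Reagents that add atoms: none
Why: Yamaguchi esterification activates the hindered α-branched acrylic acid as a mixed anhydride and acylates the secondary allylic C14 alcohol on oxygen, so C14 keeps its configuration.

Step 19
Reactants: 32 acetal ester
Product: 33 (3R,4E)-5-oxo-4-{2-[(1S,4aS,8aS)-5,5,8a-trimethyl-2-methylidenedecahydronaphthalen-1-yl]ethylidene}tetrahydrofuran-3-yl (2E)-2-(2-oxoethyl)-4-[(1S,4aS,8aS)-5,5,8a-trimethyl-2-methylidenedecahydronaphthalen-1-yl]but-2-enoate (target)
Conditions: PPTS, acetone/H2O (9:1), 45 °C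
Reagents that add atoms: water, O
Why: Mild acid hydrolysis of the dimethyl acetal unmasks the C15 aldehyde under conditions that should leave both exocyclic alkenes, the allylic ester and the lactone intact.

**Compound list**

1 | 5-chloropent-1-yne | C#CCCCCl | starting material
2 | acetaldehyde | CC=O | starting material
3 | [(1E)-5-chloro-2-methylpent-1-en-1-yl]dimethylalane (not isolated) | C[Al](C)/C=C(\C)CCCCl | intermediate
4 | (3E)-7-chloro-4-methylhept-3-en-2-ol (racemic) | CC(O)/C=C(\C)CCCCl | intermediate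
5 | tert-butyl{[(3E)-7-chloro-4-methylhept-3-en-2-yl]oxy}dimethylsilane | CC(O[Si](C)(C)C(C)(C)C)/C=C(\C)CCCCl | intermediate
6 | 3-methylbut-2-enal | CC(C)=CC=O | starting material
7 | {(4E)-6-[(tert-butyldimethylsilyl)oxy]-4-methylhept-4-en-1-yl}magnesium chloride (not isolated) | CC(O[Si](C)(C)C(C)(C)C)/C=C(\C)CCC[Mg]Cl | intermediate
8 | trimethylsilyl enol ether of 9 (not isolated) | CC(O[Si](C)(C)C(C)(C)C)/C=C(\C)CCCC(C)(C)/C=C/O[Si](C)(C)C | intermediate
9 | (7E)-9-[(tert-butyldimethylsilyl)oxy]-3,3,7-trimethyldec-7-enal | CC(O[Si](C)(C)C(C)(C)C)/C=C(\C)CCCC(C)(C)CC=O | intermediate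
10 | (7E)-9-hydroxy-3,3,7-trimethyldec-7-enal | CC(O)/C=C(\C)CCCC(C)(C)CC=O | intermediate
11 | (7E)-3,3,7-trimethyl-9-oxodec-7-enal | CC(=O)/C=C(\C)CCCC(C)(C)CC=O | intermediate
12 | (1S,2R)-2,6,6-trimethyl-2-(2-oxopropyl)cyclohexane-1-carbaldehyde (not isolated) | O=C[C@H]1C(C)(C)CCC[C@]1(C)CC(C)=O | intermediate
13 | (4aS,8aR)-5,5,8a-trimethyl-4a,5,6,7,8,8a-hexahydronaphthalen-2(1H)-one | O=C1C=C[C@H]2C(C)(C)CCC[C@]2(C)C1 | intermediate
14 | methyl bromoacetate | COC(=O)CBr | starting material
15 | methyl 2-[(1S,4aS,8aS)-5,5,8a-trimethyl-2-oxo-1,2,4a,5,6,7,8,8a-octahydronaphthalen-1-yl]acetate | O=C1C=C[C@H]2C(C)(C)CCC[C@]2(C)[C@@H]1CC(=O)OC | intermediate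
16 | methyl 2-[(1S,4aS,8aS)-5,5,8a-trimethyl-2-oxodecahydronaphthalen-1-yl]acetate (not isolated) | O=C1CC[C@H]2C(C)(C)CCC[C@]2(C)[C@@H]1CC(=O)OC | intermediate
17 | methyl 2-[(1R,4aS,8aS)-5,5,8a-trimethyl-2-oxodecahydronaphthalen-1-yl]acetate | O=C1CC[C@H]2C(C)(C)CCC[C@]2(C)[C@H]1CC(=O)OC | intermediate
18 | methyl 2-[(1S,4aS,8aS)-5,5,8a-trimethyl-2-methylidenedecahydronaphthalen-1-yl]acetate | C=C1CC[C@H]2C(C)(C)CCC[C@]2(C)[C@H]1CC(=O)OC | intermediate
19 | 2-[(1S,4aS,8aS)-5,5,8a-trimethyl-2-methylidenedecahydronaphthalen-1-yl]acetaldehyde | C=C1CC[C@H]2C(C)(C)CCC[C@]2(C)[C@H]1CC=O | intermediate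
20 | triethyl phosphonoacetate | CCOC(=O)CP(=O)(OCC)OCC | starting material
21 | 2-bromo-1,1-dimethoxyethane | COC(CBr)OC | starting material
22 | ethyl 2-(diethoxyphosphoryl)-4,4-dimethoxybutanoate | CCOC(=O)C(CC(OC)OC)P(=O)(OCC)OCC | intermediate
23 | ethyl (2E)-2-(2,2-dimethoxyethyl)-4-[(1S,4aS,8aS)-5,5,8a-trimethyl-2-methylidenedecahydronaphthalen-1-yl]but-2-enoate | C=C1CC[C@H]2C(C)(C)CCC[C@]2(C)[C@H]1C/C=C(\CC(OC)OC)C(=O)OCC | intermediate
24 | (2E)-2-(2,2-dimethoxyethyl)-4-[(1S,4aS,8aS)-5,5,8a-trimethyl-2-methylidenedecahydronaphthalen-1-yl]but-2-enoic acid | C=C1CC[C@H]2C(C)(C)CCC[C@]2(C)[C@H]1C/C=C(\CC(OC)OC)C(=O)O | intermediate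
25 | (R)-4-hydroxydihydrofuran-2(3H)-one | O[C@H]1COC(=O)C1 | starting material
26 | (R)-4-[(tert-butyldimethylsilyl)oxy]dihydrofuran-2(3H)-one | CC(C)(C)[Si](C)(C)O[C@H]1COC(=O)C1 | intermediate
27 | aldol adduct, 3,4-trans, both carbinol epimers | CC(C)(C)[Si](C)(C)O[C@H]1COC(=O)[C@@H]1C(O)C[C@H]1C(=C)CC[C@H]2C(C)(C)CCC[C@]12C | intermediate
28 | methanesulfonate of 27 (not isolated) | CC(C)(C)[Si](C)(C)O[C@H]1COC(=O)[C@@H]1C(OS(C)(=O)=O)C[C@H]1C(=C)CC[C@H]2C(C)(C)CCC[C@]12C | intermediate
29 | (3E,4R)-4-[(tert-butyldimethylsilyl)oxy]-3-{2-[(1S,4aS,8aS)-5,5,8a-trimethyl-2-methylidenedecahydronaphthalen-1-yl]ethylidene}dihydrofuran-2(3H)-one | CC(C)(C)[Si](C)(C)O[C@H]1COC(=O)/C1=C/C[C@H]1C(=C)CC[C@H]2C(C)(C)CCC[C@]12C | intermediate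
30 | isocoronarin D, (3E,4R)-4-hydroxy-3-{2-[(1S,4aS,8aS)-5,5,8a-trimethyl-2-methylidenedecahydronaphthalen-1-yl]ethylidene}dihydrofuran-2(3H)-one | O[C@H]1COC(=O)/C1=C/C[C@H]1C(=C)CC[C@H]2C(C)(C)CCC[C@]12C | intermediate
31 | mixed anhydride of 24 with 2,4,6-trichlorobenzoic acid (not isolated) | C=C1CC[C@H]2C(C)(C)CCC[C@]2(C)[C@H]1C/C=C(\CC(OC)OC)C(=O)OC(=O)c1c(Cl)cc(Cl)cc1Cl | intermediate
32 | acetal ester of 24 with 30 | C=C1CC[C@H]2C(C)(C)CCC[C@]2(C)[C@H]1C/C=C(\CC(OC)OC)C(=O)O[C@H]1COC(=O)/C1=C/C[C@H]1C(=C)CC[C@H]2C(C)(C)CCC[C@]12C | intermediate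
33 | CNP0274315.1 | C=C1CC[C@H]2C(C)(C)CCC[C@]2(C)[C@H]1C/C=C(\CC=O)C(=O)O[C@H]1COC(=O)/C1=C/C[C@H]1C(=C)CC[C@H]2C(C)(C)CCC[C@]12C | target

**Count.** Total steps: 19. Longest linear sequence: 15 steps (steps 1–10, then 15–19).

**Steps most likely to fail**

1. Step 6 (Proposed new method). The enamine may add too slowly to the doubly β-substituted enone, or the addition may revert before dehydration; facial or cis/trans selectivity may also be insufficient. The fallback uses known chemistry, sets out from 11 and returns at 19. Compound 11 is cyclised without asymmetric induction by the acid-catalysed Robinson-type sequence (p-TsOH, toluene, reflux): the aldehyde enol adds to the protonated enone and aldol condensation follows, giving racemic trans-5,5,8a-trimethyl-4a,5,6,7,8,8a-hexahydronaphthalen-2(1H)-one F1. Alkylation as in step 7, but with (1R,2S,5R)-menthyl bromoacetate, gives the menthyl esters F2. Hydrogenation and base equilibration as in step 8 leave two diastereomers that differ only in the sense of the decalin; the (1R,4aS,8aS) keto ester F3 is separated by crystallisation or chromatography, a classical resolution through a covalent auxiliary. Wittig methylenation as in step 9 gives the menthyl ester F4, and iBu2AlH at −78 °C releases the auxiliary and aldehyde 19.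

2. Step 7. SN2 alkylation at the carbon next to the quaternary centre may be slow, so that proton exchange, dialkylation or O-alkylation take over. The fallback sets out from 13 and returns at 17. The lithium dienolate of 13 is trapped with Me3SiCl as the 2-silyloxy diene F5. ZnBr2-mediated alkylation of F5 with methyl 2-chloro-2-(phenylthio)acetate, an SN1-type thionium electrophile that tolerates hindered enol ethers, gives the α-phenylthio ester F6. Raney Ni under H2 in ethanol removes sulfur and saturates the C6–C7 double bond, and K2CO3 in MeOH equilibrates the resulting C9 epimers to 17 as in step 8.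

3. Step 15. The lactone enolate may lose the silyloxy group by β-elimination before it meets the aldehyde. The fallback sets out from 19 and returns at 29, replacing steps 15 and 16 by one olefination. (4S)-3-Bromo-4-hydroxydihydrofuran-2(3H)-one F7 (from calcium L-threonate and HBr in acetic acid) is silylated with tBuMe2SiCl and imidazole to the silyl ether F8. PPh3 converts F8 into the phosphonium bromide F9, and Et3N deprotonates it to the stabilised ylide F10, which is far less basic than the lithium enolate. Wittig reaction of F10 with 19 in toluene at 60 °C gives 29 directly.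

**Further compounds**

F1 | step 6 | racemic trans-5,5,8a-trimethyl-4a,5,6,7,8,8a-hexahydronaphthalen-2(1H)-one | O=C1C=CC2C(C)(C)CCCC2(C)C1
F2 | step 6 | (1R,2S,5R)-menthyl 2-(5,5,8a-trimethyl-2-oxo-1,2,4a,5,6,7,8,8a-octahydronaphthalen-1-yl)acetate, both decalin enantiomers | C[C@@H]1CC[C@H]([C@@H](C1)OC(=O)CC1C(=O)C=CC2C(C)(C)CCCC12C)C(C)C
F3 | step 6 | (1R,2S,5R)-menthyl 2-[(1R,4aS,8aS)-5,5,8a-trimethyl-2-oxodecahydronaphthalen-1-yl]acetate | C[C@@H]1CC[C@H]([C@@H](C1)OC(=O)C[C@H]1C(=O)CC[C@H]2C(C)(C)CCC[C@]12C)C(C)C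
F4 | step 6 | (1R,2S,5R)-menthyl 2-[(1S,4aS,8aS)-5,5,8a-trimethyl-2-methylidenedecahydronaphthalen-1-yl]acetate | C[C@@H]1CC[C@H]([C@@H](C1)OC(=O)C[C@H]1C(=C)CC[C@H]2C(C)(C)CCC[C@]12C)C(C)C
F5 | step 7 | trimethyl{[(4aS,8aS)-5,5,8a-trimethyl-4a,5,6,7,8,8a-hexahydronaphthalen-2-yl]oxy}silane | C[Si](C)(C)OC1=C[C@@]2(C)CCCC(C)(C)[C@@H]2C=C1
F6 | step 7 | methyl 2-(phenylthio)-2-[(4aS,8aS)-5,5,8a-trimethyl-2-oxo-1,2,4a,5,6,7,8,8a-octahydronaphthalen-1-yl]acetate, mixture of epimers | O=C1C=C[C@H]2C(C)(C)CCC[C@]2(C)C1C(Sc1ccccc1)C(=O)OC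
F7 | step 15 | (4S)-3-bromo-4-hydroxydihydrofuran-2(3H)-one | O[C@H]1COC(=O)C1Br
F8 | step 15 | (4S)-3-bromo-4-[(tert-butyldimethylsilyl)oxy]dihydrofuran-2(3H)-one | CC(C)(C)[Si](C)(C)O[C@H]1COC(=O)C1Br
F9 | step 15 | {(4S)-4-[(tert-butyldimethylsilyl)oxy]-2-oxotetrahydrofuran-3-yl}triphenylphosphonium bromide | CC(C)(C)[Si](C)(C)O[C@H]1COC(=O)C1[P+](c1ccccc1)(c1ccccc1)c1ccccc1.[Br-]
F10 | step 15 | (4S)-4-[(tert-butyldimethylsilyl)oxy]-3-(triphenylphosphoranylidene)dihydrofuran-2(3H)-one | CC(C)(C)[Si](C)(C)O[C@H]1COC(=O)C1=P(c1ccccc1)(c1ccccc1)c1ccccc1
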